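## Retrosynthetic overview

1. Target 8 is two identical 2,3-dibromo-4,5-dihydroxyphenyl rings joined by one sp3 carbon (C7H2) at C1 and C1′. Each C1 lies para to a phenol oxygen (C4–OH), and both ortho positions of that phenol (C3–Br, C5–O) are blocked.
2. The C7–C1′ bond is cut to a second molecule of the same p-hydroxybenzyl alcohol, not to an Ar–H partner: 2 × 4 → 7 + CH2O + H2O. The sequence copies the presumed biosynthesis: p-quinone methide, ipso attack at C1′, then retro-aldol loss of the C1′–CH2OH carbon.
3. Monomer 4 comes from vanillin (1) by double bromination and reduction of the aldehyde. No ring is formed in the route; both arenes come intact from vanillin.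
4. The vanillin O-methyl group stays on until the end, so that each ring has only one phenoxide and C6–H remains meta to it and unactivated. Both methyl groups are removed in the last step.

Key step: step 3

Remark: the target has no stereocentre and no hindered axis, so it is achiral. The SMILES carries no stereodescriptor and no enantiocontrol is needed. Ring numbering used below: C1 bears the bridge C7, C2 and C3 bear Br, C4 and C5 bear O, C6 bears H.

## Route

Step 1
Reactants: 1 vanillin (4-hydroxy-3-methoxybenzaldehyde)
Product: 3 2,3-dibromo-4-hydroxy-5-methoxybenzaldehyde (5,6-dibromovanillin), via 5-bromovanillin 2 (not isolated)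
Conditions: Br2 (1.05 equiv), AcOH, rt; then Fe powder (cat.), Br2 (1.2 equiv), 60 °C
Reagents that add atoms: bromine, BrBr
Why: In this twofold electrophilic aromatic bromination the free OH directs the first bromine to its only open ortho position (vanillin C5), and the Lewis-acid-assisted second bromine goes para to OMe (vanillin C6) rather than to the crowded C2 between CHO and OMe.

Step 2
Reactants: 3 2,3-dibromo-4-hydroxy-5-methoxybenzaldehyde
Product: 4 2,3-dibromo-4-hydroxy-5-methoxybenzyl alcohol
Conditions: NaBH4 (1.5 equiv), THF–H2O, 0 °C; then cold aq NH4Cl (pH about 7)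
Reagents that add atoms: none
Why: Borohydride reduction of an aryl aldehyde leaves the aryl bromides, phenol and OMe untouched, and the cold near-neutral work-up avoids early ionisation of the labile p-hydroxybenzyl alcohol.

Step 3
Reactants: 4 2,3-dibromo-4-hydroxy-5-methoxybenzyl alcohol (two molecules, one as electrophile precursor, one as nucleophile)
Product: 7 bis(2,3-dibromo-4-hydroxy-5-methoxyphenyl)methane, via p-quinone methide 5 (not isolated), via ipso-adduct dienone 6 (not isolated)
Conditions: aq NaOH (1 M, 2.5 equiv), 1,4-dioxane, high concentration, 110 °C (sealed tube), Ar; then 1 M HCl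
Reagents that add atoms: none
Why: The phenoxide of 4 expels hydroxide from its para benzylic carbon to give p-quinone methide 5, a second phenoxide of 4 adds through its para carbon C1′ (1,6-addition, ipso to CH2OH) to form the C7–C1′ bond in dienone 6, and retro-aldol (retro-Lederer–Manasse) fragmentation of the hydroxymethyl arm of 6 expels formaldehyde and restores the arene. The closest known reaction type is the base- or heat-induced self-condensation of 3,5-disubstituted 4-hydroxybenzyl alcohols (2,6-dialkylphenol and syringyl types) to bis(4-hydroxyaryl)methanes with loss of formaldehyde, familiar from phenol–formaldehyde resin and lignin model chemistry, and 4 belongs to this class. No ring is closed and 7 has no stereocentre; the quaternary carbon of 6 forms as a racemate and is erased in the fragmentation. The step needs C- over O-attack and C1′ over C6′ attack: the phenoxide charge reaches only C1′, C3′ and C5′, adducts at C3′ (Br) and C5′ (OMe) can only revert, and C6′–H is meta to O− and therefore unactivated. Aryl benzyl and dibenzyl ethers re-ionise to 5 under these conditions, so the material should funnel into the irreversible loss of formaldehyde. Product 7 has no free ortho or para position and ipso attack on it only exchanges benzyl groups, so the condensation should stop at the dimer, while the main risk is that the two bromines weaken the phenoxide as donor and nucleophile, hence the elevated temperature.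

Step 4
Reactants: 7 bis(2,3-dibromo-4-hydroxy-5-methoxyphenyl)methane
Product: 8 bis(2,3-dibromo-4,5-dihydroxyphenyl)methane (target)
Conditions: BBr3 (6 equiv), CH2Cl2, −78 °C to rt; then ice–H2O
Reagents that add atoms: none
Why: In this Lewis-acid aryl methyl ether cleavage boron binds the ether oxygen and bromide attacks the methyl carbon by SN2, which leaves the aryl bromides and the CH2 bridge untouched and is the usual end-game for brominated catechol methyl ethers.

## Compound list

1 | vanillin (4-hydroxy-3-methoxybenzaldehyde) | COc1cc(C=O)ccc1O | starting material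
2 | 5-bromovanillin (3-bromo-4-hydroxy-5-methoxybenzaldehyde) | COc1cc(C=O)cc(Br)c1O | intermediate (not isolated)
3 | 2,3-dibromo-4-hydroxy-5-methoxybenzaldehyde (5,6-dibromovanillin) | COc1cc(C=O)c(Br)c(Br)c1O | intermediate
4 | 2,3-dibromo-4-hydroxy-5-methoxybenzyl alcohol | OCc1cc(OC)c(O)c(Br)c1Br | intermediate
5 | 2,3-dibromo-6-methoxy-4-methylidenecyclohexa-2,5-dien-1-one (p-quinone methide) | C=C1C=C(OC)C(=O)C(Br)=C1Br | intermediate (not isolated)
6 | 2,3-dibromo-4-[(2,3-dibromo-4-hydroxy-5-methoxyphenyl)methyl]-4-(hydroxymethyl)-6-methoxycyclohexa-2,5-dien-1-one (racemic, transient) | OCC1(Cc2cc(OC)c(O)c(Br)c2Br)C=C(OC)C(=O)C(Br)=C1Br | intermediate (not isolated)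
7 | bis(2,3-dibromo-4-hydroxy-5-methoxyphenyl)methane | COc1cc(Cc2cc(OC)c(O)c(Br)c2Br)c(Br)c(Br)c1O | intermediate
8 | bis(2,3-dibromo-4,5-dihydroxyphenyl)methane | Oc1cc(Cc2cc(O)c(O)c(Br)c2Br)c(Br)c(Br)c1O | target

Total step count: 4. Longest linear sequence: 4.

## Steps most likely to fail

**Step 3.**
- Risk: hydroxide loss from the electron-poor phenoxide may be sluggish, and ipso attack next to the C2 bromine may be slow. The material could then rest at the ether stage or be diverted by hydride transfer from formaldehyde to the quinone methide.
- Fallback (sets out from 3, returns at 7): part of 3 is oxidised by Pinnick oxidation (NaClO2, NaH2PO4, 2-methyl-2-butene, t-BuOH–H2O) to 2,3-dibromo-4-hydroxy-5-methoxybenzoic acid F1.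
- F1 is then protodecarboxylated (cat. Ag2CO3, AcOH, DMSO, 120 °C; helped by the ortho bromine and the para hydroxyl) to 2,3-dibromo-6-methoxyphenol F2.
- F2 has a free C–H para to its OH. Its condensation with alcohol 4 (aq NaOH, heat, through 5, or cat. H2SO4 in AcOH) is therefore an ordinary C–H hydroxybenzylation of a phenol. It ends by tautomerisation instead of C–C cleavage and should give 7.

**Step 1.**
- Risk: ipso attack of bromine at the carbon para to the free OH could cause loss of the formyl group. The second bromination could also stall, or spill over to C2.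
- Fallback (sets out from 1, returns at 3): the order and the directing group are reversed. Vanillin is acetylated (Ac2O, pyridine) to 4-formyl-2-methoxyphenyl acetate F3.
- With the phenol masked, OMe directs bromination (Br2, KBr, H2O, or Br2, NaOAc, AcOH) to its para position, which gives 5-bromo-4-formyl-2-methoxyphenyl acetate F4.
- Hydrolysis (aq HCl, heat) frees 2-bromo-4-hydroxy-5-methoxybenzaldehyde F5 (6-bromovanillin). Its OH then directs a mild, uncatalysed bromination (Br2, AcOH, rt) to the remaining ortho position to give 3.

**Step 4.**
- Risk: ether cleavage may be incomplete on the poorly soluble tetrabromide, or acid may protonate para to OH and break or scramble the bridge.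
- Fallback (sets out from 3, returns at 8): the methyl group is removed before the bridge exists. Chelation-assisted cleavage of the o-hydroxyanisole unit of 3 (AlCl3, pyridine, CH2Cl2, reflux) should give 2,3-dibromo-4,5-dihydroxybenzaldehyde F6.
- NaBH4 reduction (THF–H2O, 0 °C) gives 2,3-dibromo-4,5-dihydroxybenzyl alcohol F7 (lanosol).
- F7 is self-condensed without protecting groups in degassed dilute aqueous acid with warming. The path runs through 2,3-dibromo-6-hydroxy-4-methylidenecyclohexa-2,5-dien-1-one F8 and the ipso adduct 2,3-dibromo-4-[(2,3-dibromo-4,5-dihydroxyphenyl)methyl]-6-hydroxy-4-(hydroxymethyl)cyclohexa-2,5-dien-1-one F9, which loses formaldehyde to give 8 directly.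
- The price of this fallback is competition from attack at C6–H, which is ortho to the second free OH.

## Further compounds

F1 | step 3 | 2,3-dibromo-4-hydroxy-5-methoxybenzoic acid | COc1cc(C(=O)O)c(Br)c(Br)c1O
F2 | step 3 | 2,3-dibromo-6-methoxyphenol | COc1ccc(Br)c(Br)c1O
F3 | step 1 | 4-formyl-2-methoxyphenyl acetate (vanillin acetate) | COc1cc(C=O)ccc1OC(C)=O
F4 | step 1 | 5-bromo-4-formyl-2-methoxyphenyl acetate (6-bromovanillin acetate) | COc1cc(C=O)c(Br)cc1OC(C)=O
F5 | step 1 | 2-bromo-4-hydroxy-5-methoxybenzaldehyde (6-bromovanillin) | COc1cc(C=O)c(Br)cc1O
F6 | step 4 | 2,3-dibromo-4,5-dihydroxybenzaldehyde | O=Cc1cc(O)c(O)c(Br)c1Br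
F7 | step 4 | 2,3-dibromo-4,5-dihydroxybenzyl alcohol (lanosol) | OCc1cc(O)c(O)c(Br)c1Br
F8 | step 4 | 2,3-dibromo-6-hydroxy-4-methylidenecyclohexa-2,5-dien-1-one | C=C1C=C(O)C(=O)C(Br)=C1Br
F9 | step 4 | 2,3-dibromo-4-[(2,3-dibromo-4,5-dihydroxyphenyl)methyl]-6-hydroxy-4-(hydroxymethyl)cyclohexa-2,5-dien-1-one (racemic, transient) | OCC1(Cc2cc(O)c(O)c(Br)c2Br)C=C(O)C(=O)C(Br)=C1Br
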